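The route builds the hexasubstituted benzene ring of the chroman last, cutting C5–C6, C7–C8 and C4a–C5. Light converts a dihydropyranyl diazomethyl ketone into a vinylketene, which is intercepted by a ketal-bearing siloxyalkyne; this single operation closes the benzene ring and installs three differently sourced oxygens: the C5 hydroxyl from the ketene carbonyl, the C7 silyl ether from the alkyne and the C8a ether oxygen from the enol ether of the pyran ring, with the masked C6 acetyl between C5 and C7 and C8 left free for the pyrone link. The precursor is a (3R)-3-silyloxy-2,2-dimethyl-3,4-dihydro-2H-pyran bearing a diazoacetyl group at C6; its stereocentre comes from an oxazaborolidine reduction.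

Key step: step 9

Assumption: 2,2-dimethylcyclopentane-1,3-dione is taken as a purchasable diketone; if it had to be made, C-methylation of 2-methylcyclopentane-1,3-dione would supply it.

Step 1
Reactants: 1 2,2-dimethylcyclopentane-1,3-dione
Product: 2 (3R)-3-hydroxy-2,2-dimethylcyclopentan-1-one
Conditions: (S)-1-methyl-3,3-diphenyltetrahydro-1H,3H-pyrrolo[1,2-c][1,3,2]oxazaborole (10 mol %), BH3·SMe2 (0.6 equiv), slow addition of 1, THF, −20 °C; MeOH quench
Reagents that add atoms: none
Why: Corey–Bakshi–Shibata reduction of one of two homotopic carbonyls, in which the oxazaborolidine–borane complex should deliver hydride to the face set by the quaternary C2 (large) against the ring CH2 (small), which for the (S)-catalyst gives the (R)-carbinol, while sub-stoichiometric borane limits diol formation.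

Step 2
Reactants: 2 (3R)-3-hydroxy-2,2-dimethylcyclopentan-1-one
Product: 3 (3R)-3-(tert-butyldimethylsilyloxy)-2,2-dimethylcyclopentan-1-one
Conditions: t-BuMe2SiOTf, 2,6-lutidine, CH2Cl2, 0 °C
Reagents that add atoms: tert-butyldimethylsilyl trifluoromethanesulfonate, CC(C)(C)[Si](C)(C)OS(=O)(=O)C(F)(F)F
Why: Silylation with a silyl triflate and a hindered pyridine base caps the hindered secondary alcohol without retro-aldol cleavage, so the later lactone never carries a free hydroxyl that could translactonise.

Step 3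
Reactants: 3 (3R)-3-(tert-butyldimethylsilyloxy)-2,2-dimethylcyclopentan-1-one
Product: 4 (5R)-5-(tert-butyldimethylsilyloxy)-6,6-dimethyltetrahydro-2H-pyran-2-one
Conditions: mCPBA, NaHCO3, CH2Cl2, 0 °C → rt
Reagents that add atoms: 3-chloroperoxybenzoic acid, OOC(=O)c1cccc(Cl)c1
Why: Baeyer–Villiger oxidation in which the quaternary carbon should migrate in preference to the CH2 group, placing the ring oxygen on the gem-dimethyl carbon and leaving the silyloxy stereocentre untouched.

Step 4
Reactants: 4 (5R)-5-(tert-butyldimethylsilyloxy)-6,6-dimethyltetrahydro-2H-pyran-2-one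
Product: 5 (3R)-3-(tert-butyldimethylsilyloxy)-2,2-dimethyl-3,4-dihydro-2H-pyran-6-yl diphenyl phosphate
Conditions: KN(SiMe3)2, (PhO)2P(O)Cl, THF/DMPU, −78 °C
Reagents that add atoms: diphenyl chlorophosphate, O=P(Cl)(Oc1ccccc1)Oc1ccccc1
Why: O-Phosphorylation of the potassium enolate of the lactone (only C3 is enolisable) should give a cyclic ketene acetal phosphate, which is more robust than the corresponding triflate yet still undergoes oxidative addition to zerovalent palladium.

Step 5
Reactants: 5 (3R)-3-(tert-butyldimethylsilyloxy)-2,2-dimethyl-3,4-dihydro-2H-pyran-6-yl diphenyl phosphate; 6 tributyl(1-ethoxyvinyl)stannane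
Product: 8 1-[(3R)-3-(tert-butyldimethylsilyloxy)-2,2-dimethyl-3,4-dihydro-2H-pyran-6-yl]ethan-1-one, via ethoxyvinyl diene 7 (not isolated)
Conditions: Pd(PPh3)4 (5 mol %), LiCl (3 equiv), THF, 65 °C; then 0.5 M aq. HCl, THF, 0 °C
Reagents that add atoms: water, O
Why: Stille coupling at the C–O bond of the ketene acetal phosphate (LiCl assists transmetalation) followed by mild acid hydrolysis of the more basic exocyclic ethyl enol ether, the ring enol ether of the resulting 2-alkoxy enone being deactivated towards protonation and the silyl ether stable to brief dilute acid.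

Step 6
Reactants: 8 1-[(3R)-3-(tert-butyldimethylsilyloxy)-2,2-dimethyl-3,4-dihydro-2H-pyran-6-yl]ethan-1-one
Product: 10 2-diazo-1-[(3R)-3-(tert-butyldimethylsilyloxy)-2,2-dimethyl-3,4-dihydro-2H-pyran-6-yl]ethan-1-one, via trifluoroacetyl diketone 9 (not isolated)
Conditions: LiN(SiMe3)2, THF, −78 °C; CF3CO2CH2CF3; then 4-acetamidobenzenesulfonyl azide, Et3N, H2O (1 equiv), MeCN, rt
Reagents that add atoms: 4-acetamidobenzenesulfonyl azide, CC(=O)Nc1ccc(cc1)S(=O)(=O)N=[N+]=[N-]; 2,2,2-trifluoroethyl trifluoroacetate, O=C(OCC(F)(F)F)C(F)(F)F (its trifluoroacetyl group is carried only by 9)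
Why: Detrifluoroacetylative diazo transfer (Regitz type), in which kinetic deprotonation of the methyl group and Claisen trifluoroacetylation activate that carbon for diazo transfer and the adduct collapses with loss of the trifluoroacetyl group as its sulfonamide, a sequence suited to enolisable α,β-unsaturated methyl ketones.

Step 7
Reactants: 11 ethyl pyruvate
Product: 12 ethyl 2-methyl-1,3-dioxolane-2-carboxylate
Conditions: HOCH2CH2OH, p-toluenesulfonic acid monohydrate (cat.), toluene, Dean–Stark, reflux
Reagents that add atoms: ethylene glycol, OCCO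
Why: Acid-catalysed ketalisation of the activated α-keto ester carbonyl with azeotropic removal of water should give the dioxolane that masks the future acetyl group through the basic and photochemical steps.

Step 8
Reactants: 12 ethyl 2-methyl-1,3-dioxolane-2-carboxylate
Product: 15 triisopropyl[(2-methyl-1,3-dioxolan-2-yl)ethynyloxy]silane, via lithium dibromoenolate 13 (not isolated), via lithium ynolate 14 (not isolated)
Conditions: CH2Br2, lithium 2,2,6,6-tetramethylpiperidide (2.2 equiv), THF, −78 °C; n-BuLi, −78 → 0 °C; i-Pr3SiCl, 0 °C → rt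
Reagents that add atoms: dibromomethane, BrCBr; chlorotriisopropylsilane, CC(C)[Si](Cl)(C(C)C)C(C)C
Why: Kowalski ester homologation stopped at the ynolate, in which dibromomethyllithium adds to the ester to give dibromo enolate 13, bromine–lithium exchange triggers 1,2-migration of the ketal carbon to ynolate 14, and the bulky silyl chloride reacts at oxygen.

Step 9
Reactants: 10 2-diazo-1-[(3R)-3-(tert-butyldimethylsilyloxy)-2,2-dimethyl-3,4-dihydro-2H-pyran-6-yl]ethan-1-one; 15 triisopropyl[(2-methyl-1,3-dioxolan-2-yl)ethynyloxy]silane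
Product: 20 (3R)-3-(tert-butyldimethylsilyloxy)-2,2-dimethyl-6-(2-methyl-1,3-dioxolan-2-yl)-7-(triisopropylsilyloxy)chroman-5-ol, via vinylketene 16 (not isolated), via vinylcyclobutenone 17 (not isolated), via dienylketene 18 (not isolated), via cyclohexadienone 19 (not isolated)
Conditions: 15 (2 equiv), hν (254 nm, low-pressure Hg lamps, quartz), degassed ClCH2CH2Cl, rt; then 80 °C in the dark
Reagents that add atoms: none
Why: Irradiation expels N2 and the dihydropyranyl group migrates (photochemical Wolff rearrangement) to give vinylketene 16, whose ketene carbon is attacked by the nucleophilic, ketal-bearing carbon of siloxyalkyne 15 in a polarised (2+2) cycloaddition that gives 4-vinylcyclobutenone 17. A 4π electrocyclic ring opening of 17 gives dienylketene 18, and the benzene ring is closed by a thermal 6π electrocyclisation that joins the ketene carbon to C5 of the dihydropyran (C4a–C5 of the chroman), followed by tautomerisation of dienone 19 to the phenol. The closest known reaction type is the Danheiser benzannulation in its photochemical Wolff variant with siloxyalkynes, established for alkenyl and oxygen-heteroaryl diazomethyl ketones, so the cyclic enol ether substrate is a new molecule within that class. No stereocentre is created in the product (the sp3 centres of 17 and 19 are lost on aromatisation), and C3 is remote from every bond change, so its R configuration should be carried through. The selectivity needed is regiochemical: the donor oxygen polarises the alkyne so that its carbon-substituted end bonds to the ketene carbonyl carbon, which places the masked acetyl between the new C5 hydroxyl and the C7 silyl ether and leaves C8 unsubstituted. An excess of alkyne should let the (2+2) step outrun ketene dimerisation.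

Step 10
Reactants: 20 (3R)-3-(tert-butyldimethylsilyloxy)-2,2-dimethyl-6-(2-methyl-1,3-dioxolan-2-yl)-7-(triisopropylsilyloxy)chroman-5-ol
Product: 22 1-[(3R)-3,5,7-trihydroxy-2,2-dimethylchroman-6-yl]ethan-1-one, via desilylated ketal 21 (not isolated)
Conditions: Bu4NF (4 equiv), THF, 0 → 45 °C, under argon; then 2 M aq. HCl, rt
Reagents that add atoms: water, O
Why: Fluoride should cleave the aryl triisopropylsilyl ether at once and the hindered secondary silyl ether on warming, and the dioxolane, flanked by two donor hydroxyls, should hydrolyse readily on acidification to the hydrogen-bonded aryl methyl ketone without involving the C3 carbinol centre.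

Step 11
Reactants: 23 pentan-3-one
Product: 24 trimethyl(pent-2-en-3-yloxy)silane
Conditions: Me3SiCl, NaI, Et3N, MeCN, rt
Reagents that add atoms: chlorotrimethylsilane, C[Si](C)(C)Cl
Why: Soft enolisation with Me3SiI formed in the flask and Et3N should give the silyl enol ether of this symmetrical ketone, for which regiochemistry is not an issue and the alkene geometry is irrelevant.

Step 12
Reactants: 24 trimethyl(pent-2-en-3-yloxy)silane; 25 malonyl dichloride
Product: 27 6-ethyl-4-hydroxy-5-methyl-2H-pyran-2-one, via diketo acid chloride 26 (not isolated)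
Conditions: Et2O, −78 °C → rt
Reagents that add atoms: none
Why: C-Acylation of the silyl enol ether by one acyl chloride and O-acylation of the resulting 1,3-diketone enol by the second should close the 4-hydroxy-2-pyrone, a known cyclocondensation of silyl enol ethers with malonyl dichloride.

Step 13
Reactants: 27 6-ethyl-4-hydroxy-5-methyl-2H-pyran-2-one; 22 1-[(3R)-3,5,7-trihydroxy-2,2-dimethylchroman-6-yl]ethan-1-one
Product: 30 3-{[(3R)-6-acetyl-3,5,7-trihydroxy-2,2-dimethylchroman-8-yl]methyl}-6-ethyl-4-hydroxy-5-methyl-2H-pyran-2-one, via pyrone Mannich base 28 (not isolated), via methylidenepyran-2,4-dione 29 (not isolated)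
Conditions: 27, Me2N=CH2+ I− (1.05 equiv), CHCl3, rt; then 22 (1 equiv), 45 °C
Reagents that add atoms: N,N-dimethylmethyleneiminium iodide (Eschenmoser's salt), C=[N+](C)C.[I-]
Why: Mannich reaction at the nucleophilic C3 of the pyrone gives 28, which loses dimethylamine to the Michael acceptor 29, and Friedel–Crafts-type conjugate addition of the acylphloroglucinol ring should then occur at C8, the only unsubstituted aromatic carbon, activated by the C7 hydroxyl and the ring oxygen.

Compound list
1 | 2,2-dimethylcyclopentane-1,3-dione | CC1(C)C(=O)CCC1=O | starting material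
2 | (3R)-3-hydroxy-2,2-dimethylcyclopentan-1-one | O=C1CC[C@@H](O)C1(C)C | intermediate
3 | (3R)-3-(tert-butyldimethylsilyloxy)-2,2-dimethylcyclopentan-1-one | O=C1CC[C@@H](O[Si](C)(C)C(C)(C)C)C1(C)C | intermediate
4 | (5R)-5-(tert-butyldimethylsilyloxy)-6,6-dimethyltetrahydro-2H-pyran-2-one | O=C1CC[C@@H](O[Si](C)(C)C(C)(C)C)C(C)(C)O1 | intermediate
5 | (3R)-3-(tert-butyldimethylsilyloxy)-2,2-dimethyl-3,4-dihydro-2H-pyran-6-yl diphenyl phosphate | O=P(Oc1ccccc1)(Oc1ccccc1)OC1=CC[C@@H](O[Si](C)(C)C(C)(C)C)C(C)(C)O1 | intermediate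
6 | tributyl(1-ethoxyvinyl)stannane | CCCC[Sn](CCCC)(CCCC)C(=C)OCC | starting material
7 | (3R)-3-(tert-butyldimethylsilyloxy)-6-(1-ethoxyvinyl)-2,2-dimethyl-3,4-dihydro-2H-pyran | C=C(OCC)C1=CC[C@@H](O[Si](C)(C)C(C)(C)C)C(C)(C)O1 | intermediate
8 | 1-[(3R)-3-(tert-butyldimethylsilyloxy)-2,2-dimethyl-3,4-dihydro-2H-pyran-6-yl]ethan-1-one | CC(=O)C1=CC[C@@H](O[Si](C)(C)C(C)(C)C)C(C)(C)O1 | intermediate
9 | 4,4,4-trifluoro-1-[(3R)-3-(tert-butyldimethylsilyloxy)-2,2-dimethyl-3,4-dihydro-2H-pyran-6-yl]butane-1,3-dione | O=C(CC(=O)C(F)(F)F)C1=CC[C@@H](O[Si](C)(C)C(C)(C)C)C(C)(C)O1 | intermediate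
10 | 2-diazo-1-[(3R)-3-(tert-butyldimethylsilyloxy)-2,2-dimethyl-3,4-dihydro-2H-pyran-6-yl]ethan-1-one | [N-]=[N+]=CC(=O)C1=CC[C@@H](O[Si](C)(C)C(C)(C)C)C(C)(C)O1 | intermediate
11 | ethyl pyruvate | CCOC(=O)C(C)=O | starting material
12 | ethyl 2-methyl-1,3-dioxolane-2-carboxylate | CCOC(=O)C1(C)OCCO1 | intermediate
13 | lithium 2,2-dibromo-1-(2-methyl-1,3-dioxolan-2-yl)ethen-1-olate | [Li+].[O-]C(=C(Br)Br)C1(C)OCCO1 | intermediate
14 | lithium 2-(2-methyl-1,3-dioxolan-2-yl)ethyn-1-olate | [Li+].[O-]C#CC1(C)OCCO1 | intermediate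
15 | triisopropyl[(2-methyl-1,3-dioxolan-2-yl)ethynyloxy]silane | CC1(C#CO[Si](C(C)C)(C(C)C)C(C)C)OCCO1 | intermediate
16 | 2-[(3R)-3-(tert-butyldimethylsilyloxy)-2,2-dimethyl-3,4-dihydro-2H-pyran-6-yl]ethen-1-one (vinylketene) | O=C=CC1=CC[C@@H](O[Si](C)(C)C(C)(C)C)C(C)(C)O1 | intermediate
17 | 4-[(3R)-3-(tert-butyldimethylsilyloxy)-2,2-dimethyl-3,4-dihydro-2H-pyran-6-yl]-2-(2-methyl-1,3-dioxolan-2-yl)-3-(triisopropylsilyloxy)cyclobut-2-en-1-one (both C4 epimers) | O=C1C(C2(C)OCCO2)=C(O[Si](C(C)C)(C(C)C)C(C)C)C1C3=CC[C@@H](O[Si](C)(C)C(C)(C)C)C(C)(C)O3 | intermediate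
18 | (3E)-4-[(3R)-3-(tert-butyldimethylsilyloxy)-2,2-dimethyl-3,4-dihydro-2H-pyran-6-yl]-2-(2-methyl-1,3-dioxolan-2-yl)-3-(triisopropylsilyloxy)buta-1,3-dien-1-one (dienylketene) | O=C=C(C1(C)OCCO1)/C(O[Si](C(C)C)(C(C)C)C(C)C)=C\C2=CC[C@@H](O[Si](C)(C)C(C)(C)C)C(C)(C)O2 | intermediate
19 | (3R)-3-(tert-butyldimethylsilyloxy)-2,2-dimethyl-6-(2-methyl-1,3-dioxolan-2-yl)-7-(triisopropylsilyloxy)-2,3,4,4a-tetrahydro-5H-chromen-5-one (both C4a epimers) | O=C1C(C2(C)OCCO2)=C(O[Si](C(C)C)(C(C)C)C(C)C)C=C3OC(C)(C)[C@H](O[Si](C)(C)C(C)(C)C)CC13 | intermediate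
20 | (3R)-3-(tert-butyldimethylsilyloxy)-2,2-dimethyl-6-(2-methyl-1,3-dioxolan-2-yl)-7-(triisopropylsilyloxy)chroman-5-ol | CC3(OCCO3)c1c(O)c2c(cc1O[Si](C(C)C)(C(C)C)C(C)C)OC(C)(C)[C@H](O[Si](C)(C)C(C)(C)C)C2 | intermediate
21 | (3R)-2,2-dimethyl-6-(2-methyl-1,3-dioxolan-2-yl)chromane-3,5,7-triol | CC3(OCCO3)c1c(O)c2c(cc1O)OC(C)(C)[C@H](O)C2 | intermediate
22 | 1-[(3R)-3,5,7-trihydroxy-2,2-dimethylchroman-6-yl]ethan-1-one | CC(=O)c1c(O)c2c(cc1O)OC(C)(C)[C@H](O)C2 | intermediate
23 | pentan-3-one | CCC(=O)CC | starting material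
24 | trimethyl(pent-2-en-3-yloxy)silane (E/Z mixture) | CC=C(CC)O[Si](C)(C)C | intermediate
25 | malonyl dichloride | O=C(Cl)CC(=O)Cl | starting material
26 | 4-methyl-3,5-dioxoheptanoyl chloride (racemic) | CCC(=O)C(C)C(=O)CC(=O)Cl | intermediate
27 | 6-ethyl-4-hydroxy-5-methyl-2H-pyran-2-one | CCc1oc(=O)cc(O)c1C | intermediate
28 | 3-[(dimethylamino)methyl]-6-ethyl-4-hydroxy-5-methyl-2H-pyran-2-one | CCc1oc(=O)c(CN(C)C)c(O)c1C | intermediate
29 | 6-ethyl-5-methyl-3-methylidene-2H-pyran-2,4(3H)-dione | CCC1=C(C)C(=O)C(=C)C(=O)O1 | intermediate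
30 | 3-{[(3R)-6-acetyl-3,5,7-trihydroxy-2,2-dimethylchroman-8-yl]methyl}-6-ethyl-4-hydroxy-5-methyl-2H-pyran-2-one | CCc1oc(=O)c(Cc2c(O)c(C(C)=O)c(O)c3c2OC(C)(C)[C@H](O)C3)c(O)c1C | target

Total step count: 13. Longest linear sequence: 9 steps (steps 1, 2, 3, 4, 5, 6, 9, 10, 13).

Steps most likely to fail

Step 9. The vinylketene may be lost to dimerisation, or the diazoketone to unproductive photochemistry, before the hindered ketal-bearing alkyne captures it. The fallback generates the same ketene without light. It sets out from enol phosphate 5: Pd(PPh3)4-catalysed Negishi-type coupling with the Reformatsky reagent BrZnCH2CO2Et in THF at 60 °C should give ethyl 2-[(3R)-3-(tert-butyldimethylsilyloxy)-2,2-dimethyl-3,4-dihydro-2H-pyran-6-yl]acetate F1. LiOH in THF/H2O should give lithium 2-[(3R)-3-(tert-butyldimethylsilyloxy)-2,2-dimethyl-3,4-dihydro-2H-pyran-6-yl]acetate F2, and (COCl)2 with catalytic N,N-dimethylformamide in CH2Cl2 at 0 °C should give 2-[(3R)-3-(tert-butyldimethylsilyloxy)-2,2-dimethyl-3,4-dihydro-2H-pyran-6-yl]acetyl chloride F3. Slow addition of F3 to Et3N and alkyne 15 in toluene at 80 °C should release vinylketene 16 by dehydrochlorination and carry on through 17, 18 and 19, so the fallback comes back to the route at 20.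

Step 8. The α,α-dialkoxy substituent may divert the lithium carbenoid (loss of alkoxide from the ketal carbon, or a slow 1,2-shift of the tertiary carbon), or silylation may occur on carbon. The fallback reaches the same ynolate by oxidising an acetylide. It sets out from ketal ester 12: i-Bu2AlH in CH2Cl2 at −78 °C should give 2-methyl-1,3-dioxolane-2-carbaldehyde F4, and the Ohira–Bestmann reagent (dimethyl (1-diazo-2-oxopropyl)phosphonate, K2CO3, MeOH) should give 2-ethynyl-2-methyl-1,3-dioxolane F5. Deprotonation with LiN(SiMe3)2 and oxidation with lithium tert-butyl peroxide (from t-BuOOH and LiN(SiMe3)2, THF, −78 → 0 °C) should give ynolate 14, and O-silylation with i-Pr3SiOTf returns to the route at 15.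

Step 13. The methylidene intermediate 29 may be captured by pyrone set free through retro-Mannich exchange, giving the symmetrical methylene-bis-pyrone, or may add reversibly at phenolic oxygen. The fallback inverts the polarity of the methylene transfer and sets out from triol 22. Aminomethylation with Eschenmoser's salt in CH2Cl2 at rt can occur only at C8 and should give 1-[(3R)-8-[(dimethylamino)methyl]-3,5,7-trihydroxy-2,2-dimethylchroman-6-yl]ethan-1-one F6. Heating F6 with pyrone 27 in dioxane at 90 °C should expel dimethylamine to give an ortho-quinone methide on the chroman that is captured by C3 of 27, coming back to the route at 30.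

Further compounds
F1 | step 9 | ethyl 2-[(3R)-3-(tert-butyldimethylsilyloxy)-2,2-dimethyl-3,4-dihydro-2H-pyran-6-yl]acetate | CCOC(=O)CC1=CC[C@@H](O[Si](C)(C)C(C)(C)C)C(C)(C)O1
F2 | step 9 | lithium 2-[(3R)-3-(tert-butyldimethylsilyloxy)-2,2-dimethyl-3,4-dihydro-2H-pyran-6-yl]acetate | [Li+].[O-]C(=O)CC1=CC[C@@H](O[Si](C)(C)C(C)(C)C)C(C)(C)O1
F3 | step 9 | 2-[(3R)-3-(tert-butyldimethylsilyloxy)-2,2-dimethyl-3,4-dihydro-2H-pyran-6-yl]acetyl chloride | O=C(Cl)CC1=CC[C@@H](O[Si](C)(C)C(C)(C)C)C(C)(C)O1
F4 | step 8 | 2-methyl-1,3-dioxolane-2-carbaldehyde | CC1(C=O)OCCO1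
F5 | step 8 | 2-ethynyl-2-methyl-1,3-dioxolane | CC1(C#C)OCCO1
F6 | step 13 | 1-[(3R)-8-[(dimethylamino)methyl]-3,5,7-trihydroxy-2,2-dimethylchroman-6-yl]ethan-1-one | CC(=O)c1c(O)c2c(c(CN(C)C)c1O)OC(C)(C)[C@H](O)C2
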